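Assumption: the target, methyl 2-hydroxy-6-icosyl-4-methoxybenzoate, has no stereocentre and no stereogenic double bond, so "the single enantiomer given" is simply the achiral compound itself and no stereocontrol is required.

**Retrosynthetic overview**
1. The obvious route (alkyl chain attached to a preformed resorcylate by cross-coupling, Wittig or lateral alkylation) is deliberately avoided.
2. Key step: the benzene ring (the only ring) is built last by a regioselective Diels–Alder benzannulation of ynoate 6 with Brassard-type diene 9; this one step places the ester, the chelated OH, the 4-OMe and the C20 chain.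
3. Ynoate 6 comes from docos-1-yne 3 and methyl chloroformate 4; alkyne 3 comes from 1-bromoicosane 1 and lithium acetylide 2.
4. Diene 9 comes from methyl (E)-3-methoxybut-2-enoate 7 by γ-deprotonation and O-silylation.

**Route**

Step 1
Reactants: 1 1-bromoicosane; 2 lithium acetylide–ethylenediamine complex
Product: 3 docos-1-yne
Conditions: 2 (1.5 equiv), DMSO–THF (3:1), 15 °C → rt, 12 h (1 added as a warm THF solution)
Reagents that add atoms: none
Why: Acetylide alkylation (SN2) of an unhindered primary bromide in a dipolar aprotic medium, where elimination is minor; no stereocentre is formed.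

Step 2
Reactants: 3 docos-1-yne; 4 methyl chloroformate
Product: 6 methyl tricos-2-ynoate, via lithium docosynide 5 (not isolated)
Conditions: n-BuLi (1.1 equiv), THF, −40 → 0 °C; then 4 (1.5 equiv), −78 °C → rt
Reagents that add atoms: none
Why: Quantitative deprotonation of the terminal alkyne followed by C-acylation of the lithium acetylide with excess cold chloroformate (alkynyl methoxycarbonylation), which suppresses double addition.

Step 3
Reactants: 7 methyl (E)-3-methoxybut-2-enoate
Product: 9 1,3-dimethoxy-1-(trimethylsilyloxy)buta-1,3-diene, via lithium dienolate 8 (not isolated)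
Conditions: LDA (commercial solution, 1.1 equiv), THF, −78 °C, 1 h; TMSCl (1.3 equiv), −78 °C → rt; evaporate, pentane, filter, Kugelrohr distil, use at once
Reagents that add atoms: chlorotrimethylsilane (TMSCl), C[Si](C)(C)Cl
Why: Kinetic γ-deprotonation of the vinylogous ester gives the extended dienolate, which the hard silyl chloride traps on oxygen (silyl ketene acetal formation, Brassard-type diene); the ketene-acetal geometry is irrelevant because that carbon becomes aromatic.

Step 4
Reactants: 6 methyl tricos-2-ynoate; 9 1,3-dimethoxy-1-(trimethylsilyloxy)buta-1,3-diene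
Product: 12 methyl 2-hydroxy-6-icosyl-4-methoxybenzoate, via cyclohexadiene cycloadduct 10 (not isolated), via aryl silyl ether 11 (not isolated)
Conditions: 9 (3 equiv, added in portions), neat (trace xylene), sealed tube, 140 °C, 24–36 h; then 1 M HCl, THF, rt, 30 min
Reagents that add atoms: none
Why: Diels–Alder benzannulation in which the nucleophilic CH2 terminus of the vinylketene acetal bonds to the β-carbon of the ynoate, so the ketal carbon ends up next to the ester carbon, and the 1,4-diene then aromatises by 1,4-elimination of methanol and the aryl silyl ether is cleaved by acid, giving the 2-OH/4-OMe/6-alkyl pattern with no stereocentre remaining.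

**Compound list**
1 | 1-bromoicosane | CCCCCCCCCCCCCCCCCCCCBr | starting material
2 | lithium acetylide–ethylenediamine complex | [Li+].[C-]#C.NCCN | starting material
3 | docos-1-yne | CCCCCCCCCCCCCCCCCCCCC#C | intermediate
4 | methyl chloroformate | COC(=O)Cl | starting material
5 | lithium docos-1-yn-1-ide | [Li+].CCCCCCCCCCCCCCCCCCCCC#[C-] | intermediate (not isolated)
6 | methyl tricos-2-ynoate | CCCCCCCCCCCCCCCCCCCCC#CC(=O)OC | intermediate
7 | methyl (E)-3-methoxybut-2-enoate | CO/C(C)=C/C(=O)OC | starting material
8 | lithium 1,3-dimethoxybuta-1,3-dien-1-olate (ketene-acetal geometry undefined) | [Li+].COC(=C)C=C(OC)[O-] | intermediate (not isolated)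
9 | 1,3-dimethoxy-1-(trimethylsilyloxy)buta-1,3-diene (E/Z mixture at C1=C2, both converge) | COC(=C)C=C(OC)O[Si](C)(C)C | intermediate
10 | methyl 2-icosyl-4,6-dimethoxy-6-(trimethylsilyloxy)cyclohexa-1,4-diene-1-carboxylate (racemic; its one stereocentre is destroyed on aromatisation) | CCCCCCCCCCCCCCCCCCCCC1=C(C(=O)OC)C(OC)(O[Si](C)(C)C)C=C(OC)C1 | intermediate (not isolated)
11 | methyl 2-icosyl-4-methoxy-6-(trimethylsilyloxy)benzoate | CCCCCCCCCCCCCCCCCCCCc1cc(OC)cc(O[Si](C)(C)C)c1C(=O)OC | intermediate (not isolated)
12 | methyl 2-hydroxy-6-icosyl-4-methoxybenzoate | CCCCCCCCCCCCCCCCCCCCc1cc(OC)cc(O)c1C(=O)OC | target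

**Totals**
Total step count: 4. Longest linear sequence: 3 steps (1 → 3 → 6 → 12); diene 9 is made in one convergent step.

**Three steps most likely to fail, with fallbacks**

Step 4 (most risky: a β-alkyl ynoate is a sluggish dienophile and diene 9 is thermally labile). The fallback sets out from 6 and comes back at 12 by an anionic annulation instead of a cycloaddition. Semi-hydrogenation of 6 (H2, Lindlar catalyst, quinoline, EtOAc) gives methyl (Z)-tricos-2-enoate F1. Michael–Dieckmann annulation of this with methyl acetoacetate (NaOMe, MeOH, reflux, then dilute acid) gives methyl 6-icosyl-2,4-dioxocyclohexane-1-carboxylate F2 (racemic, largely enolised; its stereocentres are lost in the next operation). Heating this with I2 in MeOH aromatises the ring and converts the non-chelated C4 oxygen into its methyl ether, giving 12. The selectivity of this last operation for the 4-OMe/2-OH pattern is expected from chelation of the C2 enol to the ester but should be confirmed.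

Step 3 (diene 9 is moisture-sensitive and may not be obtained pure). The fallback sets out from 6 and comes back at 12 using a more robust, distillable bis-silyl diene and late methylation. Methyl acetoacetate with TMSCl/Et3N gives methyl 3-(trimethylsilyloxy)but-2-enoate F3. LDA then TMSCl (THF, −78 °C) converts this into 1-methoxy-1,3-bis(trimethylsilyloxy)buta-1,3-diene F4. Diels–Alder reaction of this diene with 6 (140 °C, then HCl/THF) gives methyl 2,4-dihydroxy-6-icosylbenzoate F5. MeI (1.05 equiv), K2CO3, acetone then methylates only the free 4-OH, because the 2-OH is hydrogen-bonded to the ester, giving 12.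

Step 1 (the waxy C20 bromide dissolves poorly in DMSO, so conversion may be slow and elimination may compete). The fallback sets out from 1 and comes back at 6, replacing the C2 + C1 build-up by a C3 synthon. Dilithium propiolate (propiolic acid, 2 equiv n-BuLi, THF–HMPA, −78 °C → rt) is alkylated with 1 to give tricos-2-ynoic acid F6. Esterification of this acid (MeI, K2CO3, DMF) gives 6, bypassing compounds 3 and 5.

**Further compounds**
F1 | step 4 | methyl (Z)-tricos-2-enoate | CCCCCCCCCCCCCCCCCCCC/C=C\C(=O)OC
F2 | step 4 | methyl 6-icosyl-2,4-dioxocyclohexane-1-carboxylate (racemic, keto/enol mixture) | CCCCCCCCCCCCCCCCCCCCC1CC(=O)CC(=O)C1C(=O)OC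
F3 | step 3 | methyl 3-(trimethylsilyloxy)but-2-enoate (E/Z mixture) | CC(O[Si](C)(C)C)=CC(=O)OC
F4 | step 3 | 1-methoxy-1,3-bis(trimethylsilyloxy)buta-1,3-diene | COC(O[Si](C)(C)C)=CC(=C)O[Si](C)(C)C
F5 | step 3 | methyl 2,4-dihydroxy-6-icosylbenzoate | CCCCCCCCCCCCCCCCCCCCc1cc(O)cc(O)c1C(=O)OC
F6 | step 1 | tricos-2-ynoic acid | CCCCCCCCCCCCCCCCCCCCC#CC(=O)O
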